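**Plan**

1. Retrosynthesis (bicycle numbered C1 lactone carbonyl, O2, C3 lactone CH2, C3a, C4 ketone, C5=C6, C7, C7a): cut the CH2–C3' bond between the ethylene tether and the pyranone (alkylzinc + 3-bromopyranone), then the acyl–oxygen bond of the γ-lactone, then the ring bond C3a–C7a in a retro-[3,3] sense, which turns the cyclohexene acid into a 6-alkenyl-3-oxy δ-lactone. That lactone is cut at the vinyl–CH2OH bond, at its own acyl–oxygen bond (a 1,5-diol) and at the alkyne–carbonyl bond (δ-valerolactone + a silyl-protected butynol).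
2. Feature used: C3a (quaternary, carrying the lactone CH2 and the two-carbon tether) and C7a (carrying the hydroxyl and the lactone carbonyl) are neighbours in the cyclohexenone ring and both belong to the γ-lactone. Their bond can therefore be the σ-bond made in a Claisen rearrangement in which C7a is the α-carbon of a lactone enolate and C3a the far carbon of an allylic alkene.
3. Forward order: the open chain is built first, the δ-lactone is closed by oxidation, the carbocycle arises in the boat Ireland–Claisen step, the trans-fused γ-lactone is closed next, the ring alkene is transposed to the enone (epoxide, selenide, oxidation), and the furyl pyranone, made separately in three steps, is joined last by Negishi coupling.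
4. Stereochemistry: the only external source is the asymmetric transfer hydrogenation that sets the (R)-carbinol. The (Z)-alkene comes from trans-hydroalumination/iodination and a stereoretentive coupling. The boat transition state translates both into the (3aR,7aR) pair, in which the hydroxyl is cis to the lactone CH2 and the tether cis to the lactone carbonyl (a trans-fused γ-lactone).

Key step: step 7

Assumption: 3-ethynylfuran, tert-butyl but-2-ynoate and (tributylstannyl)methanol are taken as catalogue reagents; the hydroxy ynone of step 1 is drawn open-chain although it equilibrates with its cyclic hemiketal.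

**Route**

Step 1
Reactants: 1 oxan-2-one (δ-valerolactone); 2 tert-butyl(but-3-yn-1-yloxy)dimethylsilane
Product: 5 9-[(tert-butyldimethylsilyl)oxy]-1-hydroxynon-6-yn-5-one, via lithium acetylide 3 (not isolated), via lithium hemiketal alkoxide 4 (not isolated)
Conditions: 2, n-BuLi, THF, −78 °C; then 1, −78 °C; H2O
Reagents that add atoms: none
Why: Acylation of an alkynyllithium by a lactone: adduct 4 is stable at −78 °C and releases the ketone only on quenching, so one acetylide is taken up and the ring oxygen emerges as the primary hydroxyl.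

Step 2
Reactants: 5 9-[(tert-butyldimethylsilyl)oxy]-1-hydroxynon-6-yn-5-one
Product: 6 (5R)-9-[(tert-butyldimethylsilyl)oxy]non-6-yne-1,5-diol
Conditions: Ru[(R,R)-TsDPEN](p-cymene) (1 mol %), i-PrOH, rt
Reagents that add atoms: none
Why: Noyori–Ikariya asymmetric transfer hydrogenation of an alkynyl ketone, in which the alkynyl group plays the part of the aryl group of acetophenone-type substrates, so the (R,R)-catalyst should deliver hydride to the face that gives the (R)-carbinol; the open ketone form of 5 is the species reduced.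

Step 3
Reactants: 6 (5R)-9-[(tert-butyldimethylsilyl)oxy]non-6-yne-1,5-diol
Product: 8 (5R,6Z)-9-[(tert-butyldimethylsilyl)oxy]-7-iodonon-6-ene-1,5-diol, via cyclic alkenylalanate 7 (not isolated)
Conditions: NaAlH2(OCH2CH2OCH3)2, THF, 0 °C → rt; then I2, −78 °C → 0 °C
Reagents that add atoms: iodine, II
Why: Hydroxyl-directed trans-hydroalumination of a propargylic alcohol followed by iodinolysis of the carbon–aluminium bond with retention: hydride goes to the alkyne carbon next to the carbinol, aluminium sits on the far carbon inside a five-membered alkoxide chelate, and iodine therefore ends cis to the carbinol carbon (Z) with the silyloxyethyl group trans.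

Step 4
Reactants: 8 (5R,6Z)-9-[(tert-butyldimethylsilyl)oxy]-7-iodonon-6-ene-1,5-diol
Product: 11 (6R)-6-[(1Z)-4-[(tert-butyldimethylsilyl)oxy]-2-iodobut-1-en-1-yl]oxan-2-one, via hydroxy aldehyde 9 (not isolated), via lactol 10 (not isolated)
Conditions: TEMPO (cat.), PhI(OAc)2, CH2Cl2, rt
Reagents that add atoms: none
Why: TEMPO/PhI(OAc)2 oxidative lactonization of a 1,5-diol: the primary alcohol is oxidized first, the aldehyde is captured by the secondary hydroxyl as lactol 10 and this is oxidized on to the δ-lactone, so the allylic carbinol is never exposed as a ketone and keeps its configuration.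

Step 5
Reactants: 11 (6R)-6-[(1Z)-4-[(tert-butyldimethylsilyl)oxy]-2-iodobut-1-en-1-yl]oxan-2-one
Product: 13 (6R)-3-hydroxy-6-[(1Z)-4-[(tert-butyldimethylsilyl)oxy]-2-iodobut-1-en-1-yl]oxan-2-one (both C3 epimers), via potassium enolate 12 (not isolated)
Conditions: KN(SiMe3)2 (1.1 equiv), THF, −78 °C; 3-phenyl-2-(phenylsulfonyl)oxaziridine, −78 °C; AcOH
Reagents that add atoms: 3-phenyl-2-(phenylsulfonyl)oxaziridine, O=S(=O)(c1ccccc1)N1OC1c1ccccc1
Why: Davis α-hydroxylation of a lactone enolate with an N-sulfonyloxaziridine; the configuration at C3 does not matter because this carbon becomes trigonal again in step 7, and one equivalent of base at −78 °C should leave the alkenyl iodide untouched.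

Step 6
Reactants: 13 (6R)-3-hydroxy-6-[(1Z)-4-[(tert-butyldimethylsilyl)oxy]-2-iodobut-1-en-1-yl]oxan-2-one; 14 (tributylstannyl)methanol
Product: 15 (6R)-3-hydroxy-6-[(1Z)-4-[(tert-butyldimethylsilyl)oxy]-2-(hydroxymethyl)but-1-en-1-yl]oxan-2-one (both C3 epimers)
Conditions: Pd(PPh3)4 (5 mol %), 1,4-dioxane, 80 °C
Reagents that add atoms: none
Why: Migita–Kosugi–Stille hydroxymethylation of an alkenyl iodide; oxidative addition and reductive elimination both proceed with retention at the sp2 carbon, so CH2OH takes the place of iodine cis to C6 (Z), and insertion of zerovalent palladium into the carbon–iodine bond should be much faster than ionization of the allylic lactone.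

Step 7
Reactants: 15 (6R)-3-hydroxy-6-[(1Z)-4-[(tert-butyldimethylsilyl)oxy]-2-(hydroxymethyl)but-1-en-1-yl]oxan-2-one
Product: 19 (1R,2R)-2-[2-[(tert-butyldimethylsilyl)oxy]ethyl]-1-hydroxy-2-(hydroxymethyl)cyclohex-3-ene-1-carboxylic acid, via bis-silyl ether 16 (not isolated), via silyl ketene acetal 17 (not isolated), via silyl ester 18 (not isolated)
Conditions: Me3SiCl (6 equiv), THF, −78 °C, then LiN(iPr)2 (3.5 equiv) dropwise, −78 °C → rt; PhMe, 110 °C; then 10% aq. citric acid, MeOH, rt
Reagents that add atoms: none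
Why: LiN(iPr)2 removes the two hydroxyl protons and then the C3 proton while Me3SiCl traps each anion as it forms, so that 17 is a cyclic silyl ketene acetal holding the allyl vinyl ether array C3=C2–O1–C6–CH=C; on heating, a concerted [3,3]-sigmatropic shift makes the bond from C3 to the disubstituted alkene terminus as the allylic C6–O1 bond breaks (Ireland–Claisen rearrangement of a lactone ketene acetal, the known ring contraction of 6-alkenyl δ-lactones to cyclohex-3-enecarboxylic acids). The six-membered carbocycle is thus closed by a pericyclic ring contraction and not by an ionic exo or endo cyclization: because C4–C5 ties the two ends of the six-atom array together, only a boat transition state shaped like bicyclo[2.2.2]octane is within reach. The ketene acetal is endocyclic and has a single geometry, so the relative configuration of the two new centres rests on the (Z)-alkene alone: the CH2OSiMe3 group, cis to C6, ends trans to the carboxyl carbon and cis to the C1 oxygen, and the silyloxyethyl chain ends cis to the carboxyl carbon, which places carboxyl and CH2O trans as in the target lactone. The absolute configuration of both centres is relayed from (6R)-C6, whose alkenyl group can fold over one face of the ketene acetal only, and the two C3 epimers of 15 converge because C3 is trigonal in 17. The step needs complete O-silylation and a rearrangement that outruns loss of the silyl groups; the internal Me3SiCl quench and the strong driving force (a carboxylate from a ketene acetal) should secure both, and dilute citric acid in methanol then removes the three Me3Si groups while the primary tert-butyldimethylsilyl ether stays.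

Step 8
Reactants: 19 (1R,2R)-2-[2-[(tert-butyldimethylsilyl)oxy]ethyl]-1-hydroxy-2-(hydroxymethyl)cyclohex-3-ene-1-carboxylic acid
Product: 20 (3aR,7aR)-3a-[2-[(tert-butyldimethylsilyl)oxy]ethyl]-7a-hydroxy-3a,6,7,7a-tetrahydro-2-benzofuran-1(3H)-one
Conditions: EDC·HCl, DMAP (cat.), CH2Cl2 (high dilution), 0 °C → rt
Reagents that add atoms: none
Why: Carbodiimide/DMAP (Steglich-type) lactonization: in the half-chair with carboxyl and CH2OH both pseudoequatorial the two groups are gauche and close the trans-fused five-membered lactone by 5-exo-trig attack on the activated acyl group, the tertiary hydroxyl is too hindered to be acylated, and the silyl ether on the tether rules out the competing six-membered lactone.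

Step 9
Reactants: 20 (3aR,7aR)-3a-[2-[(tert-butyldimethylsilyl)oxy]ethyl]-7a-hydroxy-3a,6,7,7a-tetrahydro-2-benzofuran-1(3H)-one
Product: 21 3a-[2-[(tert-butyldimethylsilyl)oxy]ethyl]-4,5-epoxy-7a-hydroxyhexahydro-2-benzofuran-1(3H)-one (oxirane oxygen cis to the 7a-hydroxyl)
Conditions: mCPBA, CH2Cl2, 0 °C → rt
Reagents that add atoms: 3-chloroperbenzoic acid, O=C(OO)c1cccc(Cl)c1
Why: Prilezhaev epoxidation of the only alkene, expected on the face opposite the pseudoaxial silyloxyethyl chain of the neighbouring quaternary carbon and syn to the 7a-hydroxyl, which can hydrogen-bond to the peracid; both new stereocentres are removed again in steps 10 and 11.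

Step 10
Reactants: 21 3a-[2-[(tert-butyldimethylsilyl)oxy]ethyl]-4,5-epoxy-7a-hydroxyhexahydro-2-benzofuran-1(3H)-one
Product: 24 (3aS,4S,7aR)-3a-[2-[(tert-butyldimethylsilyl)oxy]ethyl]-4,7a-dihydroxy-3a,4,7,7a-tetrahydro-2-benzofuran-1(3H)-one, via hydroxy selenide 22 (not isolated), via selenoxide 23 (not isolated)
Conditions: (PhSe)2, NaBH4 (not in excess), EtOH, rt → 70 °C; then THF, 30% H2O2, 0 °C → rt
Reagents that add atoms: none
Why: Sharpless–Lauer conversion of an epoxide into the transposed allylic alcohol: the selenolate opens the oxirane trans-diaxially at C5, the carbon remote from the quaternary centre (Fürst–Plattner rule and steric preference coincide for this epoxide), and selenoxide 23 then undergoes syn elimination away from the carbinol carbon towards C6, leaving the C4 hydroxyl in place.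

Step 11
Reactants: 24 (3aS,4S,7aR)-3a-[2-[(tert-butyldimethylsilyl)oxy]ethyl]-4,7a-dihydroxy-3a,4,7,7a-tetrahydro-2-benzofuran-1(3H)-one
Product: 25 (3aR,7aR)-3a-[2-[(tert-butyldimethylsilyl)oxy]ethyl]-7a-hydroxy-3a,7a-dihydro-2-benzofuran-1,4(3H,7H)-dione
Conditions: Dess–Martin periodinane, CH2Cl2, rt
Reagents that add atoms: none
Why: Dess–Martin oxidation of the secondary allylic alcohol to the enone under neutral conditions, which the tertiary hydroxyl cannot undergo and which avoid retro-aldol cleavage of the resulting β-hydroxy ketone.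

Step 12
Reactants: 25 (3aR,7aR)-3a-[2-[(tert-butyldimethylsilyl)oxy]ethyl]-7a-hydroxy-3a,7a-dihydro-2-benzofuran-1,4(3H,7H)-dione
Product: 26 (3aR,7aR)-7a-hydroxy-3a-(2-hydroxyethyl)-3a,7a-dihydro-2-benzofuran-1,4(3H,7H)-dione
Conditions: HF·pyridine, THF/pyridine, 0 °C → rt
Reagents that add atoms: none
Why: Fluoride-mediated cleavage of the primary silyl ether with buffered HF·pyridine, which spares the base-sensitive β-hydroxy ketone and is mild enough that the freed hydroxyl, cis to the lactone carbonyl, should not take over the acyl group before it is iodinated (the alcohol is used at once).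

Step 13
Reactants: 26 (3aR,7aR)-7a-hydroxy-3a-(2-hydroxyethyl)-3a,7a-dihydro-2-benzofuran-1,4(3H,7H)-dione
Product: 27 (3aR,7aR)-7a-hydroxy-3a-(2-iodoethyl)-3a,7a-dihydro-2-benzofuran-1,4(3H,7H)-dione
Conditions: I2, PPh3, imidazole, CH2Cl2, 0 °C
Reagents that add atoms: iodine, II
Why: Garegg–Samuelsson (Appel-type) iodination: only the primary hydroxyl is activated by the phosphine–iodine reagent and displaced by iodide in an SN2 step, the tertiary α-hydroxy lactone being too hindered to react.

Step 14
Reactants: 28 tert-butyl but-2-ynoate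
Product: 29 tert-butyl (2E)-2,3-dibromobut-2-enoate
Conditions: Br2, CH2Cl2, 0 °C, dark
Reagents that add atoms: bromine, BrBr
Why: Electrophilic anti addition of bromine to the alkyne, which should give mainly the (E)-dibromide with the C3 bromine cis to the ester, the geometry needed for ring closure in step 16.

Step 15
Reactants: 29 tert-butyl (2E)-2,3-dibromobut-2-enoate; 30 3-ethynylfuran
Product: 31 tert-butyl (2E)-2-bromo-5-(furan-3-yl)-3-methylpent-2-en-4-ynoate
Conditions: PdCl2(PPh3)2 (3 mol %), CuI (5 mol %), Et3N, THF, rt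
Reagents that add atoms: none
Why: Sonogashira coupling, expected to be site-selective for the β-bromide because zerovalent palladium inserts faster at the electron-poor β-carbon of a 2,3-dibromo enoate than at the α-carbon, and stereoretentive, so the alkyne ends cis to the ester.

Step 16
Reactants: 31 tert-butyl (2E)-2-bromo-5-(furan-3-yl)-3-methylpent-2-en-4-ynoate
Product: 32 3-bromo-6-(furan-3-yl)-4-methyl-2H-pyran-2-one
Conditions: Ph3PAuCl (5 mol %), AgOTf (5 mol %), CH2Cl2, rt
Reagents that add atoms: none
Why: Gold-catalysed 6-endo-dig cycloisomerization (the acyclic counterpart of the isocoumarin synthesis from 2-alkynylbenzoates): the ester carbonyl oxygen attacks the gold-activated alkyne at the furyl-bearing carbon, which best supports positive charge, isobutene is lost and protodeauration gives the 2-pyranone with bromine at C3.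

Step 17
Reactants: 27 (3aR,7aR)-7a-hydroxy-3a-(2-iodoethyl)-3a,7a-dihydro-2-benzofuran-1,4(3H,7H)-dione; 32 3-bromo-6-(furan-3-yl)-4-methyl-2H-pyran-2-one
Product: 34 (3aR,7aR)-3a-[2-[6-(furan-3-yl)-4-methyl-2-oxo-2H-pyran-3-yl]ethyl]-7a-hydroxy-3a,7a-dihydro-2-benzofuran-1,4(3H,7H)-dione (CNP0550188.1), via alkylzinc iodide 33 (not isolated)
Conditions: 27, Zn dust (activated with BrCH2CH2Br and Me3SiCl), LiCl, THF, 25 °C; then 32, Pd(OAc)2 (3 mol %), SPhos (6 mol %), THF, 25–40 °C
Reagents that add atoms: none
Why: Negishi sp3–sp2 cross-coupling: zinc inserts into the primary carbon–iodine bond to give 33, which should be inert towards ketone, lactone and tertiary hydroxyl and does not add to the enone without copper or a Lewis acid, and zerovalent palladium formed from Pd(OAc)2 and SPhos joins it to the 3-bromopyranone (an α-bromo enoate) faster than β-hydride elimination; no stereocentre is touched.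

**Compound list**

1 | oxan-2-one (δ-valerolactone) | O=C1CCCCO1 | starting material
2 | tert-butyl(but-3-yn-1-yloxy)dimethylsilane | C#CCCO[Si](C)(C)C(C)(C)C | starting material
3 | [4-[(tert-butyldimethylsilyl)oxy]but-1-yn-1-yl]lithium | [Li]C#CCCO[Si](C)(C)C(C)(C)C | intermediate
4 | lithium 2-[4-[(tert-butyldimethylsilyl)oxy]but-1-yn-1-yl]oxan-2-olate | [Li+].[O-]C1(C#CCCO[Si](C)(C)C(C)(C)C)CCCCO1 | intermediate
5 | 9-[(tert-butyldimethylsilyl)oxy]-1-hydroxynon-6-yn-5-one | OCCCCC(=O)C#CCCO[Si](C)(C)C(C)(C)C | intermediate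
6 | (5R)-9-[(tert-butyldimethylsilyl)oxy]non-6-yne-1,5-diol | OCCCC[C@@H](O)C#CCCO[Si](C)(C)C(C)(C)C | intermediate
7 | sodium cyclic alkenylalanate of 6 (five-membered O–Al–C=C chelate; primary hydroxyl drawn as sodium alkoxide) | [Na+].[Na+].COCCO[Al-]1(OCCOC)O[C@H](CCCC[O-])C=C1CCO[Si](C)(C)C(C)(C)C | intermediate
8 | (5R,6Z)-9-[(tert-butyldimethylsilyl)oxy]-7-iodonon-6-ene-1,5-diol | OCCCC[C@@H](O)/C=C(\I)CCO[Si](C)(C)C(C)(C)C | intermediate
9 | (5R,6Z)-9-[(tert-butyldimethylsilyl)oxy]-5-hydroxy-7-iodonon-6-enal | O=CCCC[C@@H](O)/C=C(\I)CCO[Si](C)(C)C(C)(C)C | intermediate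
10 | (6R)-6-[(1Z)-4-[(tert-butyldimethylsilyl)oxy]-2-iodobut-1-en-1-yl]oxan-2-ol (lactol, both anomers) | OC1CCC[C@H](/C=C(\I)CCO[Si](C)(C)C(C)(C)C)O1 | intermediate
11 | (6R)-6-[(1Z)-4-[(tert-butyldimethylsilyl)oxy]-2-iodobut-1-en-1-yl]oxan-2-one | O=C1CCC[C@H](/C=C(\I)CCO[Si](C)(C)C(C)(C)C)O1 | intermediate
12 | potassium enolate of 11 | [K+].[O-]C1=CCC[C@H](/C=C(\I)CCO[Si](C)(C)C(C)(C)C)O1 | intermediate
13 | (6R)-3-hydroxy-6-[(1Z)-4-[(tert-butyldimethylsilyl)oxy]-2-iodobut-1-en-1-yl]oxan-2-one (both C3 epimers) | O=C1C(O)CC[C@H](/C=C(\I)CCO[Si](C)(C)C(C)(C)C)O1 | intermediate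
14 | (tributylstannyl)methanol | CCCC[Sn](CCCC)(CCCC)CO | starting material
15 | (6R)-3-hydroxy-6-[(1Z)-4-[(tert-butyldimethylsilyl)oxy]-2-(hydroxymethyl)but-1-en-1-yl]oxan-2-one (both C3 epimers) | O=C1C(O)CC[C@H](/C=C(\CO)CCO[Si](C)(C)C(C)(C)C)O1 | intermediate
16 | bis(trimethylsilyl) ether of 15 | O=C1C(O[Si](C)(C)C)CC[C@H](/C=C(\CO[Si](C)(C)C)CCO[Si](C)(C)C(C)(C)C)O1 | intermediate
17 | trimethylsilyl ketene acetal of 16 (2,3-bis(trimethylsilyloxy)-5,6-dihydro-4H-pyran) | C[Si](C)(C)OC1=C(O[Si](C)(C)C)CC[C@H](/C=C(\CO[Si](C)(C)C)CCO[Si](C)(C)C(C)(C)C)O1 | intermediate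
18 | trimethylsilyl (1R,2R)-2-[2-[(tert-butyldimethylsilyl)oxy]ethyl]-1-(trimethylsilyloxy)-2-[(trimethylsilyloxy)methyl]cyclohex-3-ene-1-carboxylate | C[Si](C)(C)OC(=O)[C@@]1(O[Si](C)(C)C)CCC=C[C@]1(CCO[Si](C)(C)C(C)(C)C)CO[Si](C)(C)C | intermediate
19 | (1R,2R)-2-[2-[(tert-butyldimethylsilyl)oxy]ethyl]-1-hydroxy-2-(hydroxymethyl)cyclohex-3-ene-1-carboxylic acid | OC(=O)[C@@]1(O)CCC=C[C@]1(CCO[Si](C)(C)C(C)(C)C)CO | intermediate
20 | (3aR,7aR)-3a-[2-[(tert-butyldimethylsilyl)oxy]ethyl]-7a-hydroxy-3a,6,7,7a-tetrahydro-2-benzofuran-1(3H)-one | O=C1OC[C@@]2(CCO[Si](C)(C)C(C)(C)C)C=CCC[C@]12O | intermediate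
21 | 4,5-epoxide of 20, oxirane oxygen cis to the 7a-hydroxyl | O=C1OC[C@@]2(CCO[Si](C)(C)C(C)(C)C)[C@H]3O[C@H]3CC[C@]12O | intermediate
22 | 4-hydroxy-5-(phenylselanyl) lactone (4-OH cis to 7a-OH, selenium trans to both) | O=C1OC[C@@]2(CCO[Si](C)(C)C(C)(C)C)[C@@H](O)[C@H]([Se]c3ccccc3)CC[C@]12O | intermediate
23 | selenoxide of 22 | O=C1OC[C@@]2(CCO[Si](C)(C)C(C)(C)C)[C@@H](O)[C@H]([Se](=O)c3ccccc3)CC[C@]12O | intermediate
24 | (3aS,4S,7aR)-3a-[2-[(tert-butyldimethylsilyl)oxy]ethyl]-4,7a-dihydroxy-3a,4,7,7a-tetrahydro-2-benzofuran-1(3H)-one | O=C1OC[C@@]2(CCO[Si](C)(C)C(C)(C)C)[C@@H](O)C=CC[C@]12O | intermediate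
25 | (3aR,7aR)-3a-[2-[(tert-butyldimethylsilyl)oxy]ethyl]-7a-hydroxy-3a,7a-dihydro-2-benzofuran-1,4(3H,7H)-dione | O=C1OC[C@@]2(CCO[Si](C)(C)C(C)(C)C)C(=O)C=CC[C@]12O | intermediate
26 | (3aR,7aR)-7a-hydroxy-3a-(2-hydroxyethyl)-3a,7a-dihydro-2-benzofuran-1,4(3H,7H)-dione | O=C1OC[C@@]2(CCO)C(=O)C=CC[C@]12O | intermediate
27 | (3aR,7aR)-7a-hydroxy-3a-(2-iodoethyl)-3a,7a-dihydro-2-benzofuran-1,4(3H,7H)-dione | O=C1OC[C@@]2(CCI)C(=O)C=CC[C@]12O | intermediate
28 | tert-butyl but-2-ynoate | CC#CC(=O)OC(C)(C)C | starting material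
29 | tert-butyl (2E)-2,3-dibromobut-2-enoate | C/C(Br)=C(\Br)C(=O)OC(C)(C)C | intermediate
30 | 3-ethynylfuran | C#Cc1ccoc1 | starting material
31 | tert-butyl (2E)-2-bromo-5-(furan-3-yl)-3-methylpent-2-en-4-ynoate (alkyne cis to the ester) | C/C(C#Cc1ccoc1)=C(\Br)C(=O)OC(C)(C)C | intermediate
32 | 3-bromo-6-(furan-3-yl)-4-methyl-2H-pyran-2-one | Cc1cc(-c2ccoc2)oc(=O)c1Br | intermediate
33 | alkylzinc iodide of 27 | O=C1OC[C@@]2(CC[Zn]I)C(=O)C=CC[C@]12O | intermediate
34 | (3aR,7aR)-3a-[2-[6-(furan-3-yl)-4-methyl-2-oxo-2H-pyran-3-yl]ethyl]-7a-hydroxy-3a,7a-dihydro-2-benzofuran-1,4(3H,7H)-dione (CNP0550188.1) | Cc1cc(-c2ccoc2)oc(=O)c1CC[C@@]12COC(=O)[C@@]1(O)CC=CC2=O | target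

**Count and risks**

Total steps: 17 (14 in the main line, 3 for the bromopyranone 32). Longest linear sequence: 14 steps (steps 1–13 and 17).

Step 7 (key step). What may go wrong: slow enolization next to the silyloxy group, or loss of the labile Me3Si groups from the α-oxygen or the ketene acetal before the hindered boat rearrangement (two fully substituted carbons being joined) sets in. Fallback with the same disconnection but stable acetal protection: from 15, MeOCH2Cl and iPr2NEt should give the bis(methoxymethyl) ether F1. Enolization with LiN(iPr)2/Me3SiCl gives the silyl ketene acetal F2, which is heated in toluene to the silyl ester F3 and hydrolysed on work-up to the acid F4 (the classical α-alkoxy ester Ireland–Claisen rearrangement). Me2BBr in CH2Cl2 at −78 °C then removes both methoxymethyl groups while the silyl ether stays, and the route is rejoined at 19.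

Step 17. What may go wrong: during zinc insertion the primary radical or the organozinc adds across the ring to the β-carbon of the enone (closing a bicyclo[2.2.2]octanone), or the carbon–zinc bond is protonated before transmetalation. Fallback, coupling one oxidation level earlier so that no enone is present: from 24, HF·pyridine gives the triol F5. I2/PPh3/imidazole at low temperature iodinates only the primary hydroxyl (the secondary one is neopentyl-like) to give the iodide F6. Zinc insertion gives the alkylzinc iodide F7 (not isolated), and Negishi coupling with 32 gives the allylic alcohol F8. Dess–Martin oxidation, which furan and pyranone tolerate, then gives 34.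

Step 10. What may go wrong: the selenolate must enter axially at C5 past the syn-axial side chain, and if the epoxide has formed on the other face, trans-diaxial opening would have to occur at the neopentyl carbon C4, so the opening stalls or gives the regioisomeric selenide. Fallback that avoids the epoxide: from 20, a Schenck ene reaction with singlet oxygen (O2, tetraphenylporphyrin, hν, CH2Cl2) can only take an allylic hydrogen from C6. Oxygen is therefore delivered to C4 and the double bond moves to C5=C6, giving the allylic hydroperoxide F9. Ac2O/pyridine (Kornblum–DeLaMare-type dehydration) converts it into the enone, and the route is rejoined at 25.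

**Further compounds**

F1 | step 7 | (6R)-3-(methoxymethoxy)-6-[(1Z)-4-[(tert-butyldimethylsilyl)oxy]-2-[(methoxymethoxy)methyl]but-1-en-1-yl]oxan-2-one (both C3 epimers) | O=C1C(OCOC)CC[C@H](/C=C(\COCOC)CCO[Si](C)(C)C(C)(C)C)O1
F2 | step 7 | trimethylsilyl ketene acetal of F1 | C[Si](C)(C)OC1=C(OCOC)CC[C@H](/C=C(\COCOC)CCO[Si](C)(C)C(C)(C)C)O1
F3 | step 7 | trimethylsilyl (1R,2R)-2-[2-[(tert-butyldimethylsilyl)oxy]ethyl]-1-(methoxymethoxy)-2-[(methoxymethoxy)methyl]cyclohex-3-ene-1-carboxylate | C[Si](C)(C)OC(=O)[C@@]1(OCOC)CCC=C[C@]1(CCO[Si](C)(C)C(C)(C)C)COCOC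
F4 | step 7 | (1R,2R)-2-[2-[(tert-butyldimethylsilyl)oxy]ethyl]-1-(methoxymethoxy)-2-[(methoxymethoxy)methyl]cyclohex-3-ene-1-carboxylic acid | OC(=O)[C@@]1(OCOC)CCC=C[C@]1(CCO[Si](C)(C)C(C)(C)C)COCOC
F5 | step 17 | (3aS,4S,7aR)-4,7a-dihydroxy-3a-(2-hydroxyethyl)-3a,4,7,7a-tetrahydro-2-benzofuran-1(3H)-one | O=C1OC[C@@]2(CCO)[C@@H](O)C=CC[C@]12O
F6 | step 17 | (3aS,4S,7aR)-4,7a-dihydroxy-3a-(2-iodoethyl)-3a,4,7,7a-tetrahydro-2-benzofuran-1(3H)-one | O=C1OC[C@@]2(CCI)[C@@H](O)C=CC[C@]12O
F7 | step 17 | alkylzinc iodide of F6 | O=C1OC[C@@]2(CC[Zn]I)[C@@H](O)C=CC[C@]12O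
F8 | step 17 | (3aS,4S,7aR)-3a-[2-[6-(furan-3-yl)-4-methyl-2-oxo-2H-pyran-3-yl]ethyl]-4,7a-dihydroxy-3a,4,7,7a-tetrahydro-2-benzofuran-1(3H)-one | O=C1OC[C@@]2(CCc3c(C)cc(-c4ccoc4)oc3=O)[C@@H](O)C=CC[C@]12O
F9 | step 10 | (3aS,7aR)-3a-[2-[(tert-butyldimethylsilyl)oxy]ethyl]-4-hydroperoxy-7a-hydroxy-3a,4,7,7a-tetrahydro-2-benzofuran-1(3H)-one (either C4 epimer) | O=C1OC[C@@]2(CCO[Si](C)(C)C(C)(C)C)C(OO)C=CC[C@]12O
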